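The constants show two fates for the initiator, and the constant of step 2 is far larger than that of step 1.

    free monomer + initiator → living end + monomer in chains (k1 = 1.6 × 10⁻⁴ M⁻¹ s⁻¹)
    free monomer + living end → monomer in chains + living end, rate k2*[living end]*[free monomer] (k2 = 0.090 M⁻¹ s⁻¹)
    initiator → spent initiator (k3 = 2.6 × 10⁻⁴ s⁻¹)

free monomer 1.5 M; initiator 15 mM; time 12 h

- the state of affairs at 12 h: stopped, and by what, or still going (all of the free monomer has reacted / it is still moving / forward and back rates have come level / no working catalyst is left)
- part of the free monomer gone at 12 h
- the monomer in chains standing at 12 h, as a percentage of the free monomer charged

- the reaction counts as stopped when no species that holds the free monomer changes by six tenths of a point or more over the second half of the time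
- run time (flask): 12 h

Find what is nearly constant and freeze it. Step 2 hands its living end back, and no step in the scheme removes one, so once the initiator has reacted, [living end] stands still. Free monomer then decays in a pseudo-first-order way, with lifetime 1/(k2[living end]).

To reckon [living end], take the initiator's split. At the charge, step 1 takes it at 2.40 × 10⁻⁴ s⁻¹ and step 3 at 2.6 × 10⁻⁴ s⁻¹, so at the start 48.0% of the initiator that reacts becomes living ends. Now you can solve two extreme flasks. If free monomer stayed at its charge, you would get 7.20 mM and a lifetime of 0.429 h. If that share held for the first half of the initiator and the rest gave nothing, you would get 3.60 mM and a longer lifetime, 0.857 h, the slow lifetime of free monomer.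

I expect the real flask between them, as an estimate and not a proven bound. That first half goes in 0.385 h, a little less than 0.429 h, so the share has dropped somewhat by then, and the later initiator adds some living ends at a lower share. Even at the slow lifetime, 0.0911% of the free monomer stands at 6.00 h, so I expect it used up and stopped. Steps 1 and 2 both put it into chains, so yield equals conversion.

The forecast says all of the free monomer has reacted, with 100% gone and 100% in chains. It gives one figure where I give a range: “about 5 mM living ends, which never die”.

In the flask at 12 h, all of the free monomer has reacted: 100% is gone and 100% stands in chains. Its living end reads 0.00524 M at 12.0 h, above 3.60 mM and below 7.20 mM , a lifetime of 0.589 h, shorter than the slow one. For the same flask read at 3.0 h, the two lifetimes put free monomer between 0.0918% and 3.02% , and that flask holds 1.15%.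

The numbers of this flask are assumed; what happens was integrated by code.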